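## Retrosynthetic overview

1. The esters come last: the C6 angelate goes on the 6β-alcohol from hydroxyl-directed reduction of a C6 ketone, and the C2 acetate on the free secondary alcohol. The C6 ketone and the 5β-H come from a C5=C6 alkene by C4–OH-directed epoxidation and a Meinwald hydride shift.
2. Ring B (C1, C5–C10) is closed by a Cope rearrangement that forms C1–C10. The enabling feature: in ring B the C8=C9 alkene and C5=C6 (the masked C6 oxygen) are 1,4 to each other across the C7 methylene, with C1–C10 opposite C7. This cyclohepta-1,4-diene is the product pattern of a cis-cyclopropane C6–C7–C8 carrying the arms C5=C1 and C9=C10. The benzoate rides in as the (Z)-substituent of the C9=C10 arm and therefore lands 10α.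
3. The cyclopropane comes from a (Z)-allylic alcohol (Still–Gennari olefination, reduction, reagent-controlled Charette cyclopropanation). The enol benzoate arm comes from the aldehyde via the alkyne and Ru-catalysed anti-Markovnikov addition of benzoic acid.
4. Ring A with C1–C6, CH3-15, the isopropyl group and the C4 stereocentre is the contracted six-membered ring of (S)-terpinen-4-ol (allylic oxidation for the C2 oxygen, ozonolysis, aldol condensation).
5. Order of ring formation: ring A (step 5), temporary cyclopropane (step 8), ring B (step 12).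

Key step: step 12

Remark on numbering and faces: daucane numbering is used for every intermediate, also the monocyclic ones. C1 is the quaternary ring-fusion carbon with CH3-15, C2–C4 complete ring A with the isopropyl group on C4, C5 is the ring-fusion CH, and C6–C10 complete ring B with CH3-14 on C8. α is the face of CH3-15 in the bicycle, β the other face.

Assumption: (S)-(+)-terpinen-4-ol is taken as a commercial, enantiomerically enriched starting material; an insufficient ee would be raised at a crystalline stage such as diol 4.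

## Route

Step 1
Reactants: 1 (S)-(+)-terpinen-4-ol
Product: 3 (R)-5-hydroxy-2-methyl-5-(propan-2-yl)cyclohex-2-en-1-one, via allylic alcohol 2 (not isolated)
Conditions: SeO2 (cat.), t-BuOOH, CH2Cl2, rt; then MnO2, CH2Cl2, rt
Reagents that add atoms: tert-butyl hydroperoxide, CC(C)(C)OO (oxygen relayed by the SeO2 catalyst)
Why: SeO2 allylic oxidation (ene reaction, then [2,3]-shift) should hydroxylate the ring CH2 on the more substituted alkene carbon with the double bond returning to its place, so the C4 stereocentre is not eroded by allylic transposition, and MnO2 converges both carbinol epimers to one enone.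

Step 2
Reactants: 3 (R)-5-hydroxy-2-methyl-5-(propan-2-yl)cyclohex-2-en-1-one
Product: 4 (1S,5R)-2-methyl-5-(propan-2-yl)cyclohex-2-ene-1,5-diol
Conditions: NaBH4, CeCl3·7H2O, MeOH, −78 to 0 °C
Reagents that add atoms: none
Why: Luche 1,2-reduction with axial hydride delivery on the half-chair that keeps the isopropyl group equatorial should give the equatorial alcohol, trans to the tertiary hydroxyl (the future 2β-oxygen).

Step 3
Reactants: 4 (1S,5R)-2-methyl-5-(propan-2-yl)cyclohex-2-ene-1,5-diol
Product: 5 (1S,5R)-2-methyl-5-(propan-2-yl)-1,5-bis(triethylsilyloxy)cyclohex-2-ene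
Conditions: Et3SiOTf, 2,6-lutidine, CH2Cl2, −78 to 0 °C
Reagents that add atoms: triethylsilyl trifluoromethanesulfonate, CC[Si](CC)(CC)OS(=O)(=O)C(F)(F)F
Why: Silyl ether formation with the silyl triflate protects the secondary and the hindered tertiary hydroxyl in one operation without touching a stereocentre.

Step 4
Reactants: 5 (1S,5R)-2-methyl-5-(propan-2-yl)-1,5-bis(triethylsilyloxy)cyclohex-2-ene
Product: 7 (3S,5S)-6-oxo-3-(propan-2-yl)-3,5-bis(triethylsilyloxy)heptanal, via ozonide 6 (not isolated)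
Conditions: O3, CH2Cl2, −78 °C; then PPh3, −78 °C to rt
Reagents that add atoms: ozone, [O-][O+]=O
Why: Ozonolysis with reductive work-up cleaves the only alkene to the methyl ketone and the aldehyde and leaves both stereocentres untouched.

Step 5
Reactants: 7 (3S,5S)-6-oxo-3-(propan-2-yl)-3,5-bis(triethylsilyloxy)heptanal
Product: 8 (3S,5R)-2-methyl-5-(propan-2-yl)-3,5-bis(triethylsilyloxy)cyclopent-1-ene-1-carbaldehyde
Conditions: (PhCH2)2NH2+ CF3CO2− (cat.), benzene, 50 °C
Reagents that add atoms: none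
Why: Intramolecular aldol condensation (enamine of the aldehyde onto the methyl ketone, five-membered closure, dehydration) contracts the former six-membered ring to ring A, as in the known conversion of 6-oxoheptanals into 2-methylcyclopentenecarbaldehydes.

Step 6
Reactants: 8 (3S,5R)-2-methyl-5-(propan-2-yl)-3,5-bis(triethylsilyloxy)cyclopent-1-ene-1-carbaldehyde
Product: 9 ethyl (Z)-2-methyl-3-[(3S,5R)-2-methyl-5-(propan-2-yl)-3,5-bis(triethylsilyloxy)cyclopent-1-en-1-yl]prop-2-enoate
Conditions: (CF3CH2O)2P(O)CH(CH3)CO2Et, KN(SiMe3)2, 18-crown-6, THF, −78 °C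
Reagents that add atoms: ethyl 2-[bis(2,2,2-trifluoroethoxy)phosphoryl]propanoate, CCOC(=O)C(C)P(=O)(OCC(F)(F)F)OCC(F)(F)F
Why: Still–Gennari olefination under kinetic control should give the (Z)-trisubstituted enoate with the ester cis to the ring, which later fixes the cis arrangement of the two alkenyl arms.

Step 7
Reactants: 9 ethyl (Z)-2-methyl-3-[(3S,5R)-2-methyl-5-(propan-2-yl)-3,5-bis(triethylsilyloxy)cyclopent-1-en-1-yl]prop-2-enoate
Product: 10 (Z)-2-methyl-3-[(3S,5R)-2-methyl-5-(propan-2-yl)-3,5-bis(triethylsilyloxy)cyclopent-1-en-1-yl]prop-2-en-1-ol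
Conditions: i-Bu2AlH, CH2Cl2, −78 °C
Reagents that add atoms: none
Why: 1,2-Reduction of the enoate by the aluminium hydride gives the allylic alcohol with the alkene geometry retained.

Step 8
Reactants: 10 (Z)-2-methyl-3-[(3S,5R)-2-methyl-5-(propan-2-yl)-3,5-bis(triethylsilyloxy)cyclopent-1-en-1-yl]prop-2-en-1-ol
Product: 11 {(1S,2R)-1-methyl-2-[(3S,5R)-2-methyl-5-(propan-2-yl)-3,5-bis(triethylsilyloxy)cyclopent-1-en-1-yl]cyclopropyl}methanol
Conditions: Zn(CH2I)2·DME (from Et2Zn and CH2I2), (4R,5R)-2-butyl-N,N,N′,N′-tetramethyl-1,3,2-dioxaborolane-4,5-dicarboxamide, CH2Cl2, −10 °C to rt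
Reagents that add atoms: diiodomethane, ICI
Why: Charette asymmetric Simmons–Smith cyclopropanation: the zinc alkoxide bound to the chiral dioxaborolane delivers CH2 stereospecifically to one face of the allylic alkene (reagent control, 6R,8S), so the (Z)-alkene becomes the cis-cyclopropane, while the tetrasubstituted ring alkene has no directing hydroxyl and stays.

Step 9
Reactants: 11 {(1S,2R)-1-methyl-2-[(3S,5R)-2-methyl-5-(propan-2-yl)-3,5-bis(triethylsilyloxy)cyclopent-1-en-1-yl]cyclopropyl}methanol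
Product: 12 (1S,2S)-1-methyl-2-[(3S,5R)-2-methyl-5-(propan-2-yl)-3,5-bis(triethylsilyloxy)cyclopent-1-en-1-yl]cyclopropane-1-carbaldehyde
Conditions: Dess–Martin periodinane, NaHCO3, CH2Cl2, 0 °C
Reagents that add atoms: none
Why: Dess–Martin oxidation of the neopentyl primary alcohol is mild and the quaternary α-carbon cannot epimerise (the descriptor at the second ring carbon changes by priority only).

Step 10
Reactants: 12 (1S,2S)-1-methyl-2-[(3S,5R)-2-methyl-5-(propan-2-yl)-3,5-bis(triethylsilyloxy)cyclopent-1-en-1-yl]cyclopropane-1-carbaldehyde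
Product: 13 (3S,5R)-1-[(1R,2S)-2-ethynyl-2-methylcyclopropyl]-2-methyl-5-(propan-2-yl)-3,5-bis(triethylsilyloxy)cyclopent-1-ene
Conditions: CH3C(O)C(N2)P(O)(OMe)2, K2CO3, MeOH, 0 °C to rt
Reagents that add atoms: dimethyl (1-diazo-2-oxopropyl)phosphonate, CC(=O)C(=[N+]=[N-])P(=O)(OC)OC
Why: Ohira–Bestmann (Seyferth–Gilbert) homologation turns the non-enolisable aldehyde into the terminal alkyne without touching the cyclopropane stereocentres.

Step 11
Reactants: 13 (3S,5R)-1-[(1R,2S)-2-ethynyl-2-methylcyclopropyl]-2-methyl-5-(propan-2-yl)-3,5-bis(triethylsilyloxy)cyclopent-1-ene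
Product: 14 (Z)-2-{(1S,2R)-1-methyl-2-[(3S,5R)-2-methyl-5-(propan-2-yl)-3,5-bis(triethylsilyloxy)cyclopent-1-en-1-yl]cyclopropyl}ethenyl benzoate
Conditions: [Ru(η3-CH2C(CH3)CH2)2(Ph2P(CH2)4PPh2)] (cat.), PhCO2H, toluene, 45 °C
Reagents that add atoms: benzoic acid, OC(=O)c1ccccc1
Why: Ruthenium-catalysed anti-Markovnikov addition of the carboxylic acid to the terminal alkyne via a vinylidene should give the (Z)-enol ester, which puts the future C10 benzoate on the inward position of the second alkenyl arm.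

Step 12
Reactants: 14 (Z)-2-{(1S,2R)-1-methyl-2-[(3S,5R)-2-methyl-5-(propan-2-yl)-3,5-bis(triethylsilyloxy)cyclopent-1-en-1-yl]cyclopropyl}ethenyl benzoate
Product: 15 10α-benzoyloxy-2β,4α-bis(triethylsilyloxy)dauca-5,8-diene
Conditions: toluene, 110–130 °C, sealed tube, trace BHT
Reagents that add atoms: none
Why: Thermal [3,3]-sigmatropic shift of the cis-1,2-dialkenylcyclopropane through the boat transition state (the divinylcyclopropane–cycloheptadiene Cope rearrangement is the closest known reaction type): the strained C6–C8 bond is exchanged for the C1–C10 bond and the C5=C6 and C8=C9 alkenes appear in place. Ring B is closed by ring expansion (three- to seven-membered, the alkenyl termini C1 and C10 joining above the C7 methylene), which is irreversible because cyclopropane strain is released. C1 is controlled by the cyclopropane configuration (6R,8S) from step 8, since the cyclopentenyl arm can fold over the three-membered ring with one face only (the face syn to the C4 isopropyl group), which puts CH3-15 on the α face. C10 is controlled by the (Z)-geometry of the enol benzoate, the inward benzoyloxy group ending on the same side as the inward C1 methyl (10α). The step needs stereospecificity (the concerted shift must outrun homolytic cis/trans stereomutation of the cyclopropane); the cis arrangement of the arms from the (Z)-alkene of 10 and the absence of a cis-alkyl C–H for a homodienyl 1,5-hydrogen shift secure this. Two inward substituents and bond formation on the more hindered β face raise the barrier, hence the heating.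

Step 13
Reactants: 15 10α-benzoyloxy-2β,4α-bis(triethylsilyloxy)dauca-5,8-diene
Product: 16 10α-benzoyloxydauca-5,8-diene-2β,4α-diol
Conditions: HF·pyridine, pyridine, THF, 0 °C to rt
Reagents that add atoms: none
Why: Fluoride-mediated cleavage of both triethylsilyl ethers in buffered medium should leave the allylic benzoate and the skipped diene intact.

Step 14
Reactants: 16 10α-benzoyloxydauca-5,8-diene-2β,4α-diol
Product: 17 2β-acetoxy-10α-benzoyloxydauca-5,8-dien-4α-ol
Conditions: Ac2O, pyridine, DMAP (cat.), CH2Cl2, 0 °C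
Reagents that add atoms: acetic anhydride, CC(=O)OC(C)=O
Why: Acylation takes the only secondary hydroxyl, the tertiary C4–OH being inert under these mild conditions.

Step 15
Reactants: 17 2β-acetoxy-10α-benzoyloxydauca-5,8-dien-4α-ol
Product: 18 2β-acetoxy-10α-benzoyloxy-5α,6α-epoxydauc-8-en-4α-ol
Conditions: VO(acac)2 (cat.), t-BuOOH, CH2Cl2, 0 °C to rt
Reagents that add atoms: tert-butyl hydroperoxide, CC(C)(C)OO
Why: Hydroxyl-directed epoxidation: the vanadate ester of the tertiary allylic C4–OH delivers oxygen to C5=C6 on its own (α) face, and the C8=C9 alkene, which has no allylic hydroxyl, is left.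

Step 16
Reactants: 18 2β-acetoxy-10α-benzoyloxy-5α,6α-epoxydauc-8-en-4α-ol
Product: 19 2β-acetoxy-10α-benzoyloxy-4α-hydroxy-5β-H-dauc-8-en-6-one
Conditions: BF3·OEt2 (cat.), CH2Cl2, −78 °C
Reagents that add atoms: none
Why: Meinwald rearrangement: ionisation at the tertiary C5 and a 1,2-hydride shift from C6 anti to the departing oxygen should give the C6 ketone with 5β-H (trans ring fusion, which with C6 trans to the isopropyl group should also be the thermodynamic arrangement).

Step 17
Reactants: 19 2β-acetoxy-10α-benzoyloxy-4α-hydroxy-5β-H-dauc-8-en-6-one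
Product: 20 2β-acetoxy-10α-benzoyloxy-5β-H-dauc-8-ene-4α,6β-diol
Conditions: Me4NBH(OAc)3, AcOH, MeCN, −30 °C
Reagents that add atoms: none
Why: Evans–Saksena reduction: the acyloxyborohydride bound to C4–OH delivers hydride intramolecularly to the α face of the ketone and should give the 1,3-anti diol, that is the 6β-alcohol.

Step 18
Reactants: 20 2β-acetoxy-10α-benzoyloxy-5β-H-dauc-8-ene-4α,6β-diol
Product: 21 (1R,2S,4R,5S,6S,10S)-2β-acetoxy-6β-angeloyloxy-10α-benzoyloxy-5β-H-dauc-8-en-4α-ol (CNP0248576.1)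
Conditions: (Z)-2-methylbut-2-enoic acid, 2,4,6-Cl3C6H2COCl, Et3N, toluene, rt; then 20, toluene, 75 °C
Reagents that add atoms: angelic acid, C/C=C(/C)C(O)=O
Why: Yamaguchi-type acylation with the preformed mixed anhydride, without nucleophilic catalyst or strong base, should keep the (Z)-geometry of the acyl group and take only the secondary C6–OH.

## Compound list

1 | (S)-(+)-terpinen-4-ol, (1S)-4-methyl-1-(propan-2-yl)cyclohex-3-en-1-ol | CC1=CC[C@](O)(C(C)C)CC1 | starting material
2 | (5R)-2-methyl-5-(propan-2-yl)cyclohex-2-ene-1,5-diol, both C1 epimers | CC1=CC[C@](O)(C(C)C)CC1O | intermediate (not isolated)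
3 | (R)-5-hydroxy-2-methyl-5-(propan-2-yl)cyclohex-2-en-1-one | CC1=CC[C@](O)(C(C)C)CC1=O | intermediate
4 | (1S,5R)-2-methyl-5-(propan-2-yl)cyclohex-2-ene-1,5-diol | CC1=CC[C@](O)(C(C)C)C[C@@H]1O | intermediate
5 | (1S,5R)-2-methyl-5-(propan-2-yl)-1,5-bis(triethylsilyloxy)cyclohex-2-ene | CC1=CC[C@](O[Si](CC)(CC)CC)(C(C)C)C[C@@H]1O[Si](CC)(CC)CC | intermediate
6 | secondary ozonide of 5 (1,2,4-trioxolane across the former alkene, diastereomers at the two acetal carbons) | CC12OOC(O1)C[C@](O[Si](CC)(CC)CC)(C(C)C)C[C@@H]2O[Si](CC)(CC)CC | intermediate (not isolated)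
7 | (3S,5S)-6-oxo-3-(propan-2-yl)-3,5-bis(triethylsilyloxy)heptanal | CC(=O)[C@@H](O[Si](CC)(CC)CC)C[C@@](O[Si](CC)(CC)CC)(C(C)C)CC=O | intermediate
8 | (3S,5R)-2-methyl-5-(propan-2-yl)-3,5-bis(triethylsilyloxy)cyclopent-1-ene-1-carbaldehyde | O=CC1=C(C)[C@@H](O[Si](CC)(CC)CC)C[C@@]1(O[Si](CC)(CC)CC)C(C)C | intermediate
9 | ethyl (Z)-2-methyl-3-[(3S,5R)-2-methyl-5-(propan-2-yl)-3,5-bis(triethylsilyloxy)cyclopent-1-en-1-yl]prop-2-enoate | CCOC(=O)/C(C)=C\C1=C(C)[C@@H](O[Si](CC)(CC)CC)C[C@@]1(O[Si](CC)(CC)CC)C(C)C | intermediate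
10 | (Z)-2-methyl-3-[(3S,5R)-2-methyl-5-(propan-2-yl)-3,5-bis(triethylsilyloxy)cyclopent-1-en-1-yl]prop-2-en-1-ol | OC/C(C)=C\C1=C(C)[C@@H](O[Si](CC)(CC)CC)C[C@@]1(O[Si](CC)(CC)CC)C(C)C | intermediate
11 | {(1S,2R)-1-methyl-2-[(3S,5R)-2-methyl-5-(propan-2-yl)-3,5-bis(triethylsilyloxy)cyclopent-1-en-1-yl]cyclopropyl}methanol | OC[C@@]1(C)C[C@H]1C2=C(C)[C@@H](O[Si](CC)(CC)CC)C[C@@]2(O[Si](CC)(CC)CC)C(C)C | intermediate
12 | (1S,2S)-1-methyl-2-[(3S,5R)-2-methyl-5-(propan-2-yl)-3,5-bis(triethylsilyloxy)cyclopent-1-en-1-yl]cyclopropane-1-carbaldehyde | O=C[C@@]1(C)C[C@H]1C2=C(C)[C@@H](O[Si](CC)(CC)CC)C[C@@]2(O[Si](CC)(CC)CC)C(C)C | intermediate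
13 | (3S,5R)-1-[(1R,2S)-2-ethynyl-2-methylcyclopropyl]-2-methyl-5-(propan-2-yl)-3,5-bis(triethylsilyloxy)cyclopent-1-ene | C#C[C@@]1(C)C[C@H]1C2=C(C)[C@@H](O[Si](CC)(CC)CC)C[C@@]2(O[Si](CC)(CC)CC)C(C)C | intermediate
14 | (Z)-2-{(1S,2R)-1-methyl-2-[(3S,5R)-2-methyl-5-(propan-2-yl)-3,5-bis(triethylsilyloxy)cyclopent-1-en-1-yl]cyclopropyl}ethenyl benzoate | O=C(O/C=C\[C@@]1(C)C[C@H]1C2=C(C)[C@@H](O[Si](CC)(CC)CC)C[C@@]2(O[Si](CC)(CC)CC)C(C)C)c3ccccc3 | intermediate
15 | 10α-benzoyloxy-2β,4α-bis(triethylsilyloxy)dauca-5,8-diene | C12=CCC(C)=C[C@H](OC(=O)c3ccccc3)[C@@]1(C)[C@@H](O[Si](CC)(CC)CC)C[C@@]2(O[Si](CC)(CC)CC)C(C)C | intermediate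
16 | 10α-benzoyloxydauca-5,8-diene-2β,4α-diol | C12=CCC(C)=C[C@H](OC(=O)c3ccccc3)[C@@]1(C)[C@@H](O)C[C@@]2(O)C(C)C | intermediate
17 | 2β-acetoxy-10α-benzoyloxydauca-5,8-dien-4α-ol | C12=CCC(C)=C[C@H](OC(=O)c3ccccc3)[C@@]1(C)[C@@H](OC(C)=O)C[C@@]2(O)C(C)C | intermediate
18 | 2β-acetoxy-10α-benzoyloxy-5α,6α-epoxydauc-8-en-4α-ol | C1C(C)=C[C@H](OC(=O)c4ccccc4)[C@@]2(C)[C@@H](OC(C)=O)C[C@@](O)(C(C)C)[C@]23O[C@H]13 | intermediate
19 | 2β-acetoxy-10α-benzoyloxy-4α-hydroxy-5β-H-dauc-8-en-6-one | O=C1CC(C)=C[C@H](OC(=O)c3ccccc3)[C@@]2(C)[C@@H](OC(C)=O)C[C@@](O)(C(C)C)[C@H]12 | intermediate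
20 | 2β-acetoxy-10α-benzoyloxy-5β-H-dauc-8-ene-4α,6β-diol | O[C@H]1CC(C)=C[C@H](OC(=O)c3ccccc3)[C@@]2(C)[C@@H](OC(C)=O)C[C@@](O)(C(C)C)[C@H]12 | intermediate
21 | (1R,2S,4R,5S,6S,10S)-2β-acetoxy-6β-angeloyloxy-10α-benzoyloxy-5β-H-dauc-8-en-4α-ol | C/C=C(/C)C(=O)O[C@H]1CC(C)=C[C@H](OC(=O)c2ccccc2)[C@@]2(C)[C@@H](OC(C)=O)C[C@@](O)(C(C)C)[C@H]12 | target

## Step count and risks

Total step count: 18 steps. Longest linear sequence: 18 steps (fully linear from 1).

Steps most likely to fail:

Step 12 (key step). The two inward groups (CH3 on C1, benzoyloxy on C10) and bond formation on the hindered face may slow the concerted shift so much that homolytic stereomutation of the cyclopropane (loss of the C1 configuration) or decomposition competes. The fallback sets out from aldehyde 12 and comes back at 15. Takai-type olefination with Cl2CHB(pin), CrCl2 and LiI should give the (E)-alkenylboronate F1, which has only one inward group and should rearrange at lower temperature to the allylic boronate F2. Oxidation with NaBO3·4H2O gives the 10β-alcohol F3 and MnO2 the enone F4. Corey–Bakshi–Shibata reduction, with the oxazaborolidine enantiomer chosen for hydride delivery to the β face, gives the 10α-alcohol F5. Benzoylation (PhCOCl, pyridine, DMAP) then gives 15.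

Step 16. Instead of the hydride shift, a semipinacol shift of the isopropyl group from the carbinol carbon C4, or ionisation of the allylic benzoate by the Lewis acid, may take over. The fallback sets out from epoxide 18 and comes back at 19. Homolytic epoxide opening with Cp2TiCl (from Cp2TiCl2 and Zn dust) in the presence of 1,4-cyclohexadiene breaks the C5–O bond to the tertiary radical, and hydrogen-atom transfer gives the 6α-alcohol F6. Dess–Martin oxidation then gives 19, with C5 equilibrated to the trans fusion by DBU if needed.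

Step 18. The (Z)-acyl group may isomerise to the (E)-isomer during activation, or acylation of the hindered hydroxyl may be sluggish. The fallback sets out from 20 and comes back at 21. Esterification with 2-[bis(2,2,2-trifluoroethoxy)phosphoryl]propanoic acid (DCC, DMAP) gives the phosphonate ester F7. Still–Gennari olefination with acetaldehyde (KN(SiMe3)2, 18-crown-6, THF, −78 °C) then builds the (Z)-2-methylbut-2-enoate on the molecule.

Further compounds
F1 | step 12 | (E)-alkenyl pinacolboronate from aldehyde 12 (Bpin in place of the benzoyloxy group, E geometry) | CC1(C)OB(/C=C/[C@@]2(C)C[C@H]2C3=C(C)[C@@H](O[Si](CC)(CC)CC)C[C@@]3(O[Si](CC)(CC)CC)C(C)C)OC1(C)C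
F2 | step 12 | 10β-(pinacolboryl)-2β,4α-bis(triethylsilyloxy)dauca-5,8-diene | C12=CCC(C)=C[C@@H](B3OC(C)(C)C(C)(C)O3)[C@@]1(C)[C@@H](O[Si](CC)(CC)CC)C[C@@]2(O[Si](CC)(CC)CC)C(C)C
F3 | step 12 | 2β,4α-bis(triethylsilyloxy)dauca-5,8-dien-10β-ol | C12=CCC(C)=C[C@@H](O)[C@@]1(C)[C@@H](O[Si](CC)(CC)CC)C[C@@]2(O[Si](CC)(CC)CC)C(C)C
F4 | step 12 | 2β,4α-bis(triethylsilyloxy)dauca-5,8-dien-10-one | C12=CCC(C)=CC(=O)[C@@]1(C)[C@@H](O[Si](CC)(CC)CC)C[C@@]2(O[Si](CC)(CC)CC)C(C)C
F5 | step 12 | 2β,4α-bis(triethylsilyloxy)dauca-5,8-dien-10α-ol | C12=CCC(C)=C[C@H](O)[C@@]1(C)[C@@H](O[Si](CC)(CC)CC)C[C@@]2(O[Si](CC)(CC)CC)C(C)C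
F6 | step 16 | 2β-acetoxy-10α-benzoyloxy-5β-H-dauc-8-ene-4α,6α-diol | O[C@@H]1CC(C)=C[C@H](OC(=O)c3ccccc3)[C@@]2(C)[C@@H](OC(C)=O)C[C@@](O)(C(C)C)[C@H]12
F7 | step 18 | 6β-{2-[bis(2,2,2-trifluoroethoxy)phosphoryl]propanoyloxy} ester of 20 (epimers at the phosphonate carbon) | CC(C(=O)O[C@H]1CC(C)=C[C@H](OC(=O)c2ccccc2)[C@@]2(C)[C@@H](OC(C)=O)C[C@@](O)(C(C)C)[C@H]12)P(=O)(OCC(F)(F)F)OCC(F)(F)F
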